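**Retrosynthetic overview**
1. Target 8 ⇒ diester 6: the C-6–O bond is made last, by enolate hydroxylation anti to the isopropyl group.
2. 6 ⇒ silyl dienol ether 5 + tiglic acid 3: the key C-4–O bond, by Pd-catalysed oxidative γ-acyloxylation, which sets C-4 cis to isopropyl.
3. 5 ⇒ enone ester 4 ⇒ carvotanacetone 2 + 3: the C-7–O bond, by carbonyl-directed allylic C–H acyloxylation.
4. 2 ⇒ (S)-carvone 1 by selective hydrogenation; C-5 comes from the chiral pool.
5. No ring is formed: the cyclohexenone ring of carvone is kept throughout.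

Assumption: catalysts, oxidants and other reagents named under Conditions are bought; only compounds whose carbon atoms end up in the target are numbered as starting materials.
Convention: ring positions in the "Why" lines follow carvone numbering (C-1 C=O, C-2 bearing C-7, C-3 =CH, C-4, C-5 bearing isopropyl, C-6).

Step 1
Reactants: 1 (S)-(+)-carvone [(5S)-2-methyl-5-(prop-1-en-2-yl)cyclohex-2-en-1-one]
Product: 2 (S)-carvotanacetone [(5S)-2-methyl-5-(propan-2-yl)cyclohex-2-en-1-one]
Conditions: H2 (1 atm), RhCl(PPh3)3 (1 mol%), benzene, rt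
Reagents that add atoms: none
Why: Homogeneous (Wilkinson) hydrogenation reduces only the unhindered 1,1-disubstituted isopropenyl alkene and leaves the conjugated trisubstituted enone alone; C-5 is not touched.

Step 2
Reactants: 2 (S)-carvotanacetone; 3 tiglic acid [(2E)-2-methylbut-2-enoic acid]
Product: 4 [(4S)-6-oxo-4-(propan-2-yl)cyclohex-1-en-1-yl]methyl (2E)-2-methylbut-2-enoate
Conditions: Pd(TFA)2 (10 mol%), N-acetylglycine (20 mol%), 1,4-benzoquinone (2 equiv), 3 (4 equiv), HFIP, 60 °C
Reagents that add atoms: none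
Why: Proposed new method: the ketone oxygen binds cationic Pd(II) in the enone plane next to the syn C-7 methyl group, N-acetylglycine-assisted concerted metalation–deprotonation of this allylic C–H bond gives a five-membered oxa-palladacycle that is also an allyl–palladium species, and benzoquinone-promoted attack of tiglate on its CH2 terminus gives the conjugated ester (the 3-acyloxy-2-methylene isomer would revert by SN2′ or Pd ionisation); the closest known reactions are Pd(II)/benzoquinone allylic C–H acyloxylation of simple alkenes and carbonyl-directed, amino-acid-ligand-assisted C–H palladation, neither shown for the α-methyl group of an enone; no stereocentre is formed.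

Step 3
Reactants: 4 [(4S)-6-oxo-4-(propan-2-yl)cyclohex-1-en-1-yl]methyl (2E)-2-methylbut-2-enoate
Product: 5 [(4S)-2-{[tert-butyl(dimethyl)silyl]oxy}-4-(propan-2-yl)cyclohexa-1,5-dien-1-yl]methyl (2E)-2-methylbut-2-enoate
Conditions: TBSOTf (1.3 equiv), Et3N (2.5 equiv), CH2Cl2, −78 °C to rt
Reagents that add atoms: tert-butyldimethylsilyl trifluoromethanesulfonate (TBSOTf), CC(C)(C)[Si](C)(C)OS(=O)(=O)C(F)(F)F
Why: Silyl enol ether formation by soft enolisation: O-silylation followed by γ-deprotonation (C-4) under equilibrating conditions gives the linear, fully conjugated dienol ether with a tetrasubstituted enol double bond, and no free enolate is formed that could expel the allylic tiglate; C-5 is untouched.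

Step 4
Reactants: 5 [(4S)-2-{[tert-butyl(dimethyl)silyl]oxy}-4-(propan-2-yl)cyclohexa-1,5-dien-1-yl]methyl (2E)-2-methylbut-2-enoate; 3 tiglic acid
Product: 6 [(3R,4S)-3-{[(2E)-2-methylbut-2-enoyl]oxy}-6-oxo-4-(propan-2-yl)cyclohex-1-en-1-yl]methyl (2E)-2-methylbut-2-enoate
Conditions: Pd(TFA)2 (5 mol%), LiCl (20 mol%), 1,4-benzoquinone (1.2 equiv), 3 (3 equiv), acetone, 0 °C to rt; aqueous work-up
Reagents that add atoms: none
Why: Proposed new method: Pd(II) binds the 1-silyloxy-1,3-diene on the face opposite to the isopropyl group, tiglate adds to the unsubstituted diene terminus C-4 anti to palladium (trans-acyloxypalladation, the first event of a Bäckvall 1,4-diacyloxylation) and so arrives syn to isopropyl, and the 1-silyloxy-π-allylpalladium formed collapses by loss of the silyl group to the enone and Pd(0), which benzoquinone reoxidises (a Saegusa–Ito oxidation in which C–O bond formation replaces β-hydride elimination); this sets the new C-4 centre (3R in 6) cis to isopropyl, and the closest known reactions are the Bäckvall diene diacetoxylation and the Saegusa–Ito oxidation.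

Step 5
Reactants: 6 [(3R,4S)-3-{[(2E)-2-methylbut-2-enoyl]oxy}-6-oxo-4-(propan-2-yl)cyclohex-1-en-1-yl]methyl (2E)-2-methylbut-2-enoate
Product: 8 [(3S,4R,5R)-5-hydroxy-3-{[(2E)-2-methylbut-2-enoyl]oxy}-6-oxo-4-(propan-2-yl)cyclohex-1-en-1-yl]methyl (2E)-2-methylbut-2-enoate, via sodium cross-conjugated dienolate 7 (not isolated)
Conditions: NaHMDS (1.1 equiv), THF, −78 °C; then 2-(phenylsulfonyl)-3-phenyloxaziridine (1.3 equiv), −78 °C; AcOH quench at −78 °C
Reagents that add atoms: 2-(phenylsulfonyl)-3-phenyloxaziridine (Davis oxaziridine), O=S(=O)(c1ccccc1)N1OC1c1ccccc1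
Why: Kinetic deprotonation at the only α′-CH2 (C-6) gives the cross-conjugated dienolate, which the oxaziridine oxidises on the face opposite to the C-5 isopropyl and C-4 tigloyloxy groups (both on the other face), so the new C-6 hydroxyl is trans to isopropyl (5R in 8); Davis enolate α-hydroxylation.

**Compound list**
1 | (S)-(+)-carvone, (5S)-2-methyl-5-(prop-1-en-2-yl)cyclohex-2-en-1-one | CC1=CC[C@H](C(C)=C)CC1=O | starting material
2 | (S)-carvotanacetone, (5S)-2-methyl-5-(propan-2-yl)cyclohex-2-en-1-one | CC1=CC[C@H](C(C)C)CC1=O | intermediate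
3 | tiglic acid, (2E)-2-methylbut-2-enoic acid | C/C=C(\C)C(=O)O | starting material
4 | [(4S)-6-oxo-4-(propan-2-yl)cyclohex-1-en-1-yl]methyl (2E)-2-methylbut-2-enoate | C/C=C(\C)C(=O)OCC1=CC[C@H](C(C)C)CC1=O | intermediate
5 | [(4S)-2-{[tert-butyl(dimethyl)silyl]oxy}-4-(propan-2-yl)cyclohexa-1,5-dien-1-yl]methyl (2E)-2-methylbut-2-enoate | C/C=C(\C)C(=O)OCC1=C(O[Si](C)(C)C(C)(C)C)C[C@@H](C(C)C)C=C1 | intermediate
6 | [(3R,4S)-3-{[(2E)-2-methylbut-2-enoyl]oxy}-6-oxo-4-(propan-2-yl)cyclohex-1-en-1-yl]methyl (2E)-2-methylbut-2-enoate (ring ester and isopropyl cis) | C/C=C(\C)C(=O)OCC1=C[C@H](OC(=O)/C(C)=C/C)[C@H](C(C)C)CC1=O | intermediate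
7 | sodium (3R,4R)-4-{[(2E)-2-methylbut-2-enoyl]oxy}-6-({[(2E)-2-methylbut-2-enoyl]oxy}methyl)-3-(propan-2-yl)cyclohexa-1,5-dien-1-olate (cross-conjugated dienolate of 6) | C/C=C(\C)C(=O)OCC1=C[C@H](OC(=O)/C(C)=C/C)[C@H](C(C)C)C=C1[O-].[Na+] | intermediate
8 | [(3S,4R,5R)-5-hydroxy-3-{[(2E)-2-methylbut-2-enoyl]oxy}-6-oxo-4-(propan-2-yl)cyclohex-1-en-1-yl]methyl (2E)-2-methylbut-2-enoate (ring ester cis and hydroxyl trans to isopropyl) | C/C=C(\C)C(=O)OCC1=C[C@H](OC(=O)/C(C)=C/C)[C@H](C(C)C)[C@@H](O)C1=O | target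

**Totals**
Total step count: 5. Longest linear sequence: 5 steps (1 → 2 → 4 → 5 → 6 → 8).

**Steps most likely to fail, with fallbacks**

Step 2 (new C–H acyloxylation): it may stall on the electron-poor enone or dehydrogenate the ring to a phenol. The fallback uses known chemistry, sets out from 2 and comes back at 4. Ketalisation of 2 with ethylene glycol (PPTS, benzene, Dean–Stark) gives the ketal (9S)-6-methyl-9-(propan-2-yl)-1,4-dioxaspiro[4.5]dec-6-ene F1, in which the methyl group is the only allylic C–H site on the more substituted alkene carbon. SeO2 (cat.)/t-BuOOH allylic oxidation (CH2Cl2, rt, NaBH4 work-up to reduce any enal) gives the allylic alcohol [(9S)-9-(propan-2-yl)-1,4-dioxaspiro[4.5]dec-6-en-6-yl]methanol F2. Steglich esterification with 3 (DCC, DMAP, CH2Cl2) gives the ester [(9S)-9-(propan-2-yl)-1,4-dioxaspiro[4.5]dec-6-en-6-yl]methyl (2E)-2-methylbut-2-enoate F3. PPTS in wet acetone removes the ketal and returns 4.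

Step 4 (new γ-acyloxylation): Saegusa-type dehydrogenation to a phenol, protodesilylation back to 4, or formation of the trans ester may compete. The fallback uses known chemistry, sets out from 5 and comes back at 6. Sensitised photo-oxygenation of 5 (O2, tetraphenylporphyrin, hν, CH2Cl2, −78 °C, then aqueous AcOH) adds singlet oxygen across the diene anti to isopropyl and gives the trans γ-hydroperoxy enone [(3S,4S)-3-hydroperoxy-6-oxo-4-(propan-2-yl)cyclohex-1-en-1-yl]methyl (2E)-2-methylbut-2-enoate F4. PPh3 reduces it to the trans γ-hydroxy enone [(3S,4S)-3-hydroxy-6-oxo-4-(propan-2-yl)cyclohex-1-en-1-yl]methyl (2E)-2-methylbut-2-enoate F5. Mitsunobu esterification with 3 (PPh3, DIAD, THF, 0 °C) inverts the carbinol centre and returns 6.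

Step 3 (dienol ether formation): the allylic tiglate of 4 may ionise under TBSOTf, or the cross-conjugated dienol ether may form. The fallback makes the dienol ether before any allylic ester is present, sets out from 2 and comes back at 6. Compound 2 is silylated under thermodynamic control (t-BuOK then TBSCl, THF) to the dienol ether tert-butyl(dimethyl){[(5S)-2-methyl-5-(propan-2-yl)cyclohexa-1,3-dien-1-yl]oxy}silane F6. The oxidative γ-tigloyloxylation of step 4 with 3 gives the cis ester (1R,6S)-3-methyl-4-oxo-6-(propan-2-yl)cyclohex-2-en-1-yl (2E)-2-methylbut-2-enoate F7. The carbonyl-directed C-7 tigloyloxylation of step 2 with 3 then returns 6.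

**Further compounds**
F1 | step 2 | (9S)-6-methyl-9-(propan-2-yl)-1,4-dioxaspiro[4.5]dec-6-ene | CC1=CC[C@H](C(C)C)CC12OCCO2
F2 | step 2 | [(9S)-9-(propan-2-yl)-1,4-dioxaspiro[4.5]dec-6-en-6-yl]methanol | OCC1=CC[C@H](C(C)C)CC12OCCO2
F3 | step 2 | [(9S)-9-(propan-2-yl)-1,4-dioxaspiro[4.5]dec-6-en-6-yl]methyl (2E)-2-methylbut-2-enoate | C/C=C(\C)C(=O)OCC1=CC[C@H](C(C)C)CC12OCCO2
F4 | step 4 | [(3S,4S)-3-hydroperoxy-6-oxo-4-(propan-2-yl)cyclohex-1-en-1-yl]methyl (2E)-2-methylbut-2-enoate | C/C=C(\C)C(=O)OCC1=C[C@@H](OO)[C@H](C(C)C)CC1=O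
F5 | step 4 | [(3S,4S)-3-hydroxy-6-oxo-4-(propan-2-yl)cyclohex-1-en-1-yl]methyl (2E)-2-methylbut-2-enoate | C/C=C(\C)C(=O)OCC1=C[C@@H](O)[C@H](C(C)C)CC1=O
F6 | step 3 | tert-butyl(dimethyl){[(5S)-2-methyl-5-(propan-2-yl)cyclohexa-1,3-dien-1-yl]oxy}silane | CC1=C(O[Si](C)(C)C(C)(C)C)C[C@@H](C(C)C)C=C1
F7 | step 3 | (1R,6S)-3-methyl-4-oxo-6-(propan-2-yl)cyclohex-2-en-1-yl (2E)-2-methylbut-2-enoate | CC1=C[C@H](OC(=O)/C(C)=C/C)[C@H](C(C)C)CC1=O
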